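At early times the two earlier runs, alder and larch, already lie together: at 2.50 min both hold 38.1% of their starting material, though larch was charged 2.31 times as strong as alder. Does the charge matter at all for the new flask?

| flask | starting material | coupling partner | remark | time |
|---|---|---|---|---|
| alder | 0.13 M | 0.60 M (fed, over 40 s) | run made earlier |  |
| larch | 0.30 M | 0.60 M (fed, over 40 s) | run made earlier |  |
| flask | 0.20 M | 0.600 M (fed, over 40 s) |  | 20 min |

| run | time / min | product / % | starting material / % |
|---|---|---|---|
| alder | 1.00 | 2.4 | 66.3 |
| alder | 1.50 | 3.9 | 54.4 |
| alder | 2.50 | 8.7 | 38.1 |
| alder | 4.00 | 16.7 | 23.8 |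
| alder | 8.00 | 33.8 | 12.7 |
| alder | 12.0 | 45.8 | 10.1 |
| larch | 0.833 | 2.0 | 70.3 |
| larch | 2.50 | 9.0 | 38.1 |
| larch | 4.00 | 17.3 | 24.5 |
| larch | 6.00 | 26.6 | 15.8 |
| larch | 10.0 | 40.3 | 11.7 |
| larch | 12.0 | 45.7 | 10.0 |

(standard deviation of a reading: 0.5 percentage points)

* amount of product in percent of the starting material charged, at 4.0 min, 10 min and 20 min

- percentages count the starting material that a species holds: one homo dimer A counts as two
- product is meant together with its crystals
- solid, in amounts per volume of the solution: crystals
- steps that have been proposed: 2 starting material -> homo dimer A; starting material -> product; starting material <-> intermediate B; intermediate A -> product; 2 coupling partner -> homo dimer B; crystals <-> product; starting material -> intermediate A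

At 4.00 min larch stands 0.6 percentage points above alder in product, and the charge of the new flask lies 41.2% of the way from alder to larch. The gap times that fraction, 0.25 points, is what we call the charge correction: the gap between two runs of equal coupling partner charge at one time, scaled by where a new charge lies between theirs. It is smaller than the scatter of one reading, 0.5 points, so we expect the flask to follow the curve that alder and larch share in percent.

What does that curve give? For the flask, alder plus the correction gives us 16.9% at 4.0 min. At 12.0 min the gap is −0.1 points, again within the scatter. The readings end there, so at 20 min there is no gap to scale, and that figure rests on extending the curve.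

The forecast gives 17%, 40.2% and 61%, holding that “0.20 M should follow the same curve”. At 4.0 min our figure differs slightly from its 17%, by less than the scatter.

The flask gives 16.6%, 40.1% and 60.3%.

    2 starting material → homo dimer A (k = 9.10 × 10⁻⁶ M⁻¹ s⁻¹)
    starting material → product (k = 9.70 × 10⁻⁵ s⁻¹)
    starting material ⇌ intermediate B (K = 2.50, k = 0.00430 s⁻¹)
    intermediate A → product (k = 0.00440 s⁻¹)
    2 coupling partner → homo dimer B (k = 2.10 × 10⁻⁴ M⁻¹ s⁻¹)
    crystals ⇌ product, rate k6*(cs6 - [product]) while solid is left; crystals form when [product] > cs6 (solubility = 2.30 mM, k = 0.0460 s⁻¹)
    starting material → intermediate A (k = 0.00280 s⁻¹)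

At 4.0 min the flask stands 0.30 points below our corrected figure, less than the scatter. Carried from the flask up to larch, the correction adds 0.35 points and gives 16.9%, against the 17.3% read in larch. Of the flask's 60.3% product, 58.6% stands as crystals at 20.0 min, and the ceiling on dissolved product changes nothing in the figure. With [starting material] at its charge, the flask uses starting material for homo dimer A at 0.130% of the rate of its path to intermediate A. Homo dimer A holds 0.0310% at 20.0 min.

(The runs stem from a simulated flask with constants of no real substance.)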